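**Retrosynthetic overview**
- Last bond: C15–C16, by a vinylogous Mukaiyama aldol of a silyloxyfuran with the side-chain enal of a labdane 15,18-dial. This is the only C–C bond made, and it sets C15 and C16.
- Key bond: C18–O, by 6α-hydroxyl-directed oxygenation of the peri 4α-methyl C–H (silicon tether, then Si–C to O–C). C18 and C15 are later raised to aldehydes together.
- New step: the C15–O bond and the 13E alkene, by a chirality-relayed 1,3-acetoxy shift of the tertiary allylic acetate. The C13 stereocentre is traded for the alkene geometry.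
- Rings: no carbocycle is built. Rings A and B, with C5, C6, C9, C10, the 8(17)-methylene and the 6α-oxygen, come from (+)-larixol. The butenolide ring comes preformed from 4-methylfuran-2(5H)-one and is attached last.

Assumption: (+)-larixol, the 6α-hydroxy-13-epi-manool obtained by saponifying larch turpentine, is taken as an inexpensive commercial terpenoid.

Labdane numbering is used throughout; C18 is the 4α (equatorial) carbon and C19 the 4β (axial) methyl.

**Step 1**
Reactants: 1 (+)-larixol, (13S)-labda-8(17),14-diene-6α,13-diol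
Product: 2 larixol 6,13-diacetate
Conditions: Ac2O, Et3N, DMAP (0.2 equiv), toluene, 60 °C
Reagents that add atoms: acetic anhydride, CC(=O)OC(C)=O
Why: DMAP-catalysed acyl transfer esterifies the secondary 6α-hydroxyl and, on heating, the tertiary allylic 13-hydroxyl, with retention at C6 and C13 because no C–O bond of the substrate is broken.

**Step 2**
Reactants: 2 larixol 6,13-diacetate
Product: 4 (13E)-labda-8(17),13-diene-6α,15-diol, via E-diacetate 3 (not isolated)
Conditions: Pd(OCOCF3)2 (5 mol%), tBu-box (6 mol%, whichever enantiomer leads to the 13E alkene), CH2Cl2, 0 °C to rt; then K2CO3 (0.3 equiv), MeOH, 40 °C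
Reagents that add atoms: none
Why: Proposed new method: a chirality-relayed 1,3-acyloxy shift in which the chiral divalent palladium complex binds the vinyl group, the acetate carbonyl oxygen adds to C15 anti to palladium through a six-membered acetoxonium and anti-elimination forms C13=C14 (the cyclisation-induced [3,3] allylic acetate transposition, known with PdCl2(MeCN)2 but then poorly E/Z-selective for methyl/alkyl carbinols); because both events are stereospecific, the face of C14 that palladium occupies decides, for the single (13S) acetate, whether C12 or the methyl group ends trans to C15, so the bisoxazoline antipode that holds palladium on the Re face of C14 (the mirror-image ligand is the control) converts the C13 stereocentre into the E alkene while forming the C15–O bond, the closest known reactions being the achiral palladium-catalysed acetate transposition and enantioface-selective palladium-catalysed allylic imidate rearrangements; ester exchange with methanol then frees both hydroxyls.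

**Step 3**
Reactants: 4 (13E)-labda-8(17),13-diene-6α,15-diol
Product: 5 (13E)-15-[(tert-butyldimethylsilyl)oxy]labda-8(17),13-dien-6α-ol
Conditions: TBSCl (1.05 equiv), imidazole, CH2Cl2, 0 °C
Reagents that add atoms: tert-butyldimethylsilyl chloride, CC(C)(C)[Si](C)(C)Cl
Why: Silyl ether formation is selective for the primary allylic hydroxyl over the hindered equatorial 6α-hydroxyl that is peri to the 4α-methyl, and no stereocentre is touched.

**Step 4**
Reactants: 5 (13E)-15-[(tert-butyldimethylsilyl)oxy]labda-8(17),13-dien-6α-ol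
Product: 8 (13E)-labda-8(17),13-diene-6α,15,18-triol, via hydrosilyl ether 6 (not isolated), via oxasilinane 7 (not isolated)
Conditions: Et2SiH2, [Ir(cod)OMe]2 (0.5 mol%), THF, rt; then [Rh(cod)Cl]2 (2 mol%), Xantphos, norbornene, THF, 100 °C; then Bu4NF, KHCO3, 30% H2O2, THF/MeOH, 50 °C
Reagents that add atoms: hydrogen peroxide, OO; diethylsilane, CC[SiH2]CC (its silicon is present only in 6 and 7)
Why: Hydroxyl-directed dehydrogenative C–H silylation followed by Tamao–Fleming oxidation: the 6α-O–SiEt2H group has no γ C–H (C4 and C10 are quaternary, C8 is sp2) and reaches only the peri 4α-methyl, closing a strain-free six-membered oxasilinane, so C18 rather than the axial C19 is functionalised and C4 becomes a stereocentre with the 4α-CH2OH; oxidation of Si–C proceeds with retention and fluoride frees O15 in the same flask.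

**Step 5**
Reactants: 8 (13E)-labda-8(17),13-diene-6α,15,18-triol
Product: 9 (13E)-6α-hydroxylabda-8(17),13-diene-15,18-dial
Conditions: TEMPO (20 mol%), PhI(OAc)2 (2.2 equiv), CH2Cl2, rt
Reagents that add atoms: none
Why: Oxoammonium (TEMPO) oxidation takes the two primary alcohols far faster than the hindered secondary 6α-hydroxyl, giving the E enal and the neopentyl aldehyde in one operation without touching a stereocentre (C4 is quaternary); the reagent is limited to 2.2 equivalents to avoid oxidising the 6,18-lactol on to the lactone.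

**Step 6**
Reactants: 10 4-methylfuran-2(5H)-one
Product: 11 trimethyl[(4-methylfuran-2-yl)oxy]silane
Conditions: TMSOTf, Et3N, Et2O, 0 °C
Reagents that add atoms: trimethylsilyl trifluoromethanesulfonate, C[Si](C)(C)OS(=O)(=O)C(F)(F)F
Why: Soft enolisation (silyl dienol ether formation): O-silylation of the lactone carbonyl and loss of the γ-proton to triethylamine give the aromatic 2-silyloxyfuran; no stereocentre is involved.

**Step 7**
Reactants: 9 (13E)-6α-hydroxylabda-8(17),13-diene-15,18-dial; 11 trimethyl[(4-methylfuran-2-yl)oxy]silane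
Product: 13 target, (13E,15S)-6α,15-dihydroxy-15-[(2S)-3-methyl-5-oxo-2,5-dihydrofuran-2-yl]labda-8(17),13-dien-18-al, via silyl ether 12 (not isolated)
Conditions: Ti(OiPr)4 (20 mol%), (R)-BINOL (20 mol%), Et2O, −20 °C; then AcOH/THF/H2O, rt
Reagents that add atoms: none
Why: Titanium–BINOL-catalysed vinylogous Mukaiyama aldol: C5 of the silyloxyfuran adds 1,2 to the unhindered enal (the neopentyl C18 aldehyde, flanked by quaternary C4 and the 6α-hydroxyl, reacts much more slowly) through an open synclinal transition state that favours the syn adduct, and the (R)-BINOL complex is expected, by analogy with the parent silyloxyfuran, to direct attack to the Re face of C15, making C15 and the butenolide carbon both S; mild acid then removes the silyl group.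

**Compound list**
1 | (+)-larixol, (13S)-labda-8(17),14-diene-6α,13-diol | C=C1C[C@H](O)[C@@H]2[C@](C)(CCCC2(C)C)[C@H]1CC[C@](C)(O)C=C | starting material
2 | larixol 6,13-diacetate, (13S)-labda-8(17),14-diene-6α,13-diyl diacetate | C=C1C[C@H](OC(C)=O)[C@@H]2[C@](C)(CCCC2(C)C)[C@H]1CC[C@](C)(OC(C)=O)C=C | intermediate
3 | (13E)-labda-8(17),13-diene-6α,15-diyl diacetate | C=C1C[C@H](OC(C)=O)[C@@H]2[C@](C)(CCCC2(C)C)[C@H]1CC/C(C)=C/COC(C)=O | intermediate
4 | (13E)-labda-8(17),13-diene-6α,15-diol | C=C1C[C@H](O)[C@@H]2[C@](C)(CCCC2(C)C)[C@H]1CC/C(C)=C/CO | intermediate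
5 | (13E)-15-[(tert-butyldimethylsilyl)oxy]labda-8(17),13-dien-6α-ol | C=C1C[C@H](O)[C@@H]2[C@](C)(CCCC2(C)C)[C@H]1CC/C(C)=C/CO[Si](C)(C)C(C)(C)C | intermediate
6 | 6α-O-diethylsilyl (Si–H) ether of 5 | C=C1C[C@H](O[SiH](CC)CC)[C@@H]2[C@](C)(CCCC2(C)C)[C@H]1CC/C(C)=C/CO[Si](C)(C)C(C)(C)C | intermediate
7 | oxasilinane of 5: diethylsilylene bridge from the 6α-oxygen to C18 (ring O6–Si–C18–C4–C5–C6), 4β-methyl kept | C=C1C[C@H](O3)[C@@H]2[C@](C)(CCC[C@@]2(C)C[Si]3(CC)CC)[C@H]1CC/C(C)=C/CO[Si](C)(C)C(C)(C)C | intermediate
8 | (13E)-labda-8(17),13-diene-6α,15,18-triol (4α-CH2OH, 4β-CH3) | C=C1C[C@H](O)[C@@H]2[C@](C)(CCC[C@@]2(C)CO)[C@H]1CC/C(C)=C/CO | intermediate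
9 | (13E)-6α-hydroxylabda-8(17),13-diene-15,18-dial (4α-CHO) | C=C1C[C@H](O)[C@@H]2[C@](C)(CCC[C@@]2(C)C=O)[C@H]1CC/C(C)=C/C=O | intermediate
10 | 4-methylfuran-2(5H)-one | CC1=CC(=O)OC1 | starting material
11 | trimethyl[(4-methylfuran-2-yl)oxy]silane | Cc1coc(O[Si](C)(C)C)c1 | intermediate
12 | 15-O-trimethylsilyl ether of 13 | C=C1C[C@H](O)[C@@H]2[C@](C)(CCC[C@@]2(C)C=O)[C@H]1CC/C(C)=C/[C@H](O[Si](C)(C)C)[C@H]1OC(=O)C=C1C | intermediate
13 | (13E,15S)-6α,15-dihydroxy-15-[(2S)-3-methyl-5-oxo-2,5-dihydrofuran-2-yl]labda-8(17),13-dien-18-al (CNP0113661.1) | C=C1C[C@H](O)[C@@H]2[C@](C)(CCC[C@@]2(C)C=O)[C@H]1CC/C(C)=C/[C@H](O)[C@H]1OC(=O)C=C1C | target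

**Totals**
Total step count: 7. Longest linear sequence: 6 (steps 1, 2, 3, 4, 5 and 7).

**Three steps most likely to fail**

Step 2 (the proposed new step). The ligand may not override the small intrinsic methyl/alkyl bias, giving an E/Z mixture, or the Lewis-acidic palladium may ionise the tertiary allylic acetate. The fallback uses known chemistry, sets out from 1 and comes back at 4. KMnO4 with benzyltriethylammonium chloride in CH2Cl2/water at 0 °C cleaves the vinyl carbinol to the methyl ketone 6α-hydroxy-14,15-dinorlabd-8(17)-en-13-one F1. A Horner–Wadsworth–Emmons reaction with triethyl phosphonoacetate and NaH in THF gives, after removal of the minor Z isomer on silica, ethyl (13E)-6α-hydroxylabda-8(17),13-dien-15-oate F2. Diisobutylaluminium hydride in CH2Cl2 at −78 °C reduces the ester to 4.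

Step 4. Rhodium hydride species may isomerise or hydrosilylate the 8(17)-methylene, or the six-membered silacycle may not close.

Step 7. The C18 aldehyde or the free 6α-hydroxyl may interfere with the titanium catalyst, and syn and facial selectivity with the 4-methyl donor and an enal are not established. The fallback removes the second aldehyde from the aldol by changing the order of oxidation and fragment union; it sets out from 8 and comes back at 13. MnO2 in CH2Cl2 oxidises only the allylic hydroxyl to (13E)-6α,18-dihydroxylabda-8(17),13-dien-15-al F3. The same titanium–BINOL aldol with 11 gives the silyl ether (13E,15S)-15-[(2S)-3-methyl-5-oxo-2,5-dihydrofuran-2-yl]-15-(trimethylsilyloxy)labda-8(17),13-diene-6α,18-diol F4. AcOH/THF/H2O then gives (13E,15S)-15-[(2S)-3-methyl-5-oxo-2,5-dihydrofuran-2-yl]labda-8(17),13-diene-6α,15,18-triol F5. TEMPO with N-chlorosuccinimide and Bu4NCl in CH2Cl2/aqueous NaHCO3–K2CO3 oxidises the primary neopentyl alcohol in preference to the two secondary ones and gives 13.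

**Further compounds**
F1 | step 2 | 6α-hydroxy-14,15-dinorlabd-8(17)-en-13-one | C=C1C[C@H](O)[C@@H]2[C@](C)(CCCC2(C)C)[C@H]1CCC(C)=O
F2 | step 2 | ethyl (13E)-6α-hydroxylabda-8(17),13-dien-15-oate | C=C1C[C@H](O)[C@@H]2[C@](C)(CCCC2(C)C)[C@H]1CC/C(C)=C/C(=O)OCC
F3 | step 7 | (13E)-6α,18-dihydroxylabda-8(17),13-dien-15-al | C=C1C[C@H](O)[C@@H]2[C@](C)(CCC[C@@]2(C)CO)[C@H]1CC/C(C)=C/C=O
F4 | step 7 | (13E,15S)-15-[(2S)-3-methyl-5-oxo-2,5-dihydrofuran-2-yl]-15-(trimethylsilyloxy)labda-8(17),13-diene-6α,18-diol | C=C1C[C@H](O)[C@@H]2[C@](C)(CCC[C@@]2(C)CO)[C@H]1CC/C(C)=C/[C@H](O[Si](C)(C)C)[C@H]1OC(=O)C=C1C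
F5 | step 7 | (13E,15S)-15-[(2S)-3-methyl-5-oxo-2,5-dihydrofuran-2-yl]labda-8(17),13-diene-6α,15,18-triol | C=C1C[C@H](O)[C@@H]2[C@](C)(CCC[C@@]2(C)CO)[C@H]1CC/C(C)=C/[C@H](O)[C@H]1OC(=O)C=C1C
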